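Count what is left of the charge rather than what has been made. Solid substrate goes in and ends as isomer of the product and target, and I called whatever that pair had not yet taken up the fraction left.

| flask | solid substrate | remark | time |
|---|---|---|---|
| amber | 0.35 M | run made earlier |  |
| violet | 0.55 M | run made earlier |  |
| flask | 0.25 M |  | 8.0 h |

| run | time / h | isomer of the product / % | target / % |
|---|---|---|---|
| amber | 0.833 | 17 | 36 |
| amber | 2.00 | 32 | 64 |
| amber | 4.00 | 36 | 65 |
| amber | 10.0 | 36 | 64 |
| violet | 1.33 | 20 | 38 |
| violet | 3.00 | 35 | 64 |
| violet | 6.00 | 37 | 68 |
| violet | 10.0 | 33 | 64 |

(standard deviation of a reading: 1.5 percentage points)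

- at the start none of the solid substrate is in solution
- a reading or a percentage of target counts all its forms, free or not

- share of isomer of the product in isomer of the product plus target at 4.0 min
- share of isomer of the product in isomer of the product plus target at 40 min
- share of isomer of the product in isomer of the product plus target at 8.0 h

In the amber run the fraction left was 47.0 % at 0.833 h, and by 10.0 h the pair summed to 100 %. Over that span the isomer share went from 32.1 % to 36.0 %, with each reading scattered by 1.5 percentage points. So I used a bench rule: isomer of the product equals a fixed share of one minus the fraction left. That share is the selectivity of the two paths, and pooling all the readings of both runs gave the pooled share 34.7 %.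

The rule has a border. The early question sits at 0.0800 of the earliest reading's time, and the flask holds 0.714 of the lowest earlier charge. The charge looked the more serious gap: at 10.0 h the amber run stood at 36.0 % and the violet run at 34.0 %, a difference of 2 points, which I took as a weak hint, with each reading scattered by 1.5 points. I committed to 34.7 % for both early times, and for 8.0 h to the last two amber readings pooled, 35.8 %.

The forecast gave 33 %, 33.5 % and 35.5 %, lower than mine early, holding that “any concentration dependence is weak”.

The simulation gave 34.6 %, 34.8 % and 36.1 %.

    starting material ⇌ target (K = 9.40, k = 0.0380 /min)
    starting material ⇌ isomer of the product (K = 190, k = 0.0200 /min)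
    crystals ⇌ target, rate k3*(cs3 - [target]) while solid is left; crystals form when [target] > cs3 (solubility = 9.90 mM, k = 3.10 /min)
    solid substrate ⇌ starting material, rate k4*(cs4 - [starting material]) while solid is left; crystals form when [starting material] > cs4 (solubility = 0.190 M, k = 0.0400 /min)

The half-life of isomer of the product for going back through starting material is 110 h, long against 8.0 h. In this flask at 0.800 h, 32.3 % was left as starting material and solid substrate, and 34.7 % of the rest is 23.5 %, against 23.6 % of isomer of the product in the flask. The neighbour flask with 0.062 M of solid substrate had 1.2 % left at 8.00 h, so the same reckoning gives 34.3 %, yet that flask held 43.4 % of isomer of the product.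

The readings come from a simulation for substances that don't exist.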